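Tuesday's flask is the near twin of the new one: it has the same equivalents, at half the concentration.

| flask | starting material | coupling partner | second substrate | remark | time |
|---|---|---|---|---|---|
| Saturday's | 0.20 M | 3 equiv | 0.67 equiv | run made earlier |  |
| Wednesday's | 0.20 M | 3 equiv | 1.5 equiv | run made earlier |  |
| Tuesday's | 0.10 M | 3 equiv | 1 equiv | run made earlier |  |
| flask | 0.20 M | 3.00 equiv | 1.00 equiv |  | 25 min |

- Saturday's (time / min: starting material / %, target / %): 1.33: 71.5, 20.1; 4.00: 67.7, 18.3; 8.00: 65.3, 17.1; 10.0: 63.4, 15.6; 15.0: 60.3, 14.5; 20.0: 56.9, 13.5; 25.0: 54.0, 12.1
- Wednesday's (time / min: starting material / %, target / %): 2.00: 79.8, 14.0; 3.00: 78.4, 14.1; 5.00: 78.5, 12.6; 8.00: 77.1, 13.0; 10.0: 76.6, 11.8; 15.0: 73.7, 11.8; 25.0: 70.9, 10.2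
- Tuesday's (time / min: starting material / %, target / %): 5.00: 83.9, 10.1; 10.0: 82.5, 9.7; 15.0: 80.4, 10.3; 20.0: 79.1, 9.1; 25.0: 78.4, 9.2

(scatter of a reading: 0.5 percentage points)

1. which holds at 25 min: what has brought the reaction to rest, or that it has not come to rest (it is still moving / all of the starting material has reacted / forward and back rates have come level / the coupling partner has run out first)
2. how much of the starting material has reacted by 25 min
3. how much target there is at 25 min, in percent of the starting material charged

- the numbers in the tables scatter by 0.5 percentage points (one standard deviation)
- what may be going on: starting material + coupling partner <-> target; second substrate + coupling partner -> second product; target <-> isomer of the product; coupling partner + target -> over-reaction product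
- the reaction counts as stopped when no species that holds the starting material changes by six tenths of a point or more over the second half of the time

In the earlier runs a quick burst is followed by a slow sinking of starting material and target together. I measure this drain as the points of their sum lost per minute, divided by the mean target, between the first and last settled readings:

Saturday: 0.0623 min⁻¹
Wednesday: 0.0426 min⁻¹
Tuesday: 0.0332 min⁻¹

I take the second substrate to remove its own equivalents of partner. Per unit of free partner, Saturday then reads 0.134 M⁻¹ min⁻¹ and Wednesday 0.142 M⁻¹ min⁻¹, so the drain behaves as pseudo-first-order in target at a given free partner. Taking their mean for the new flask gives: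

rate = 0.0552 min⁻¹, drain half-life = 12.6 min

The drain half-life is the time in which target, unreplaced, would lose half of itself to the drain. Tuesday's flask reads 20.9 min, longer, because it has less free partner. So Tuesday's flask gets through 1.20 half-lives in its last reading, and the new flask 1.98 by 25 min. Even at Tuesday's last target, the new flask would lose 6.3 percentage points over the second half of the time, against a stop mark of 0.6 points. I expect it to be still moving.

The forecast says it is still moving, with 38% converted (34% to 42%) and 11.8% target (10.6% to 13%), on the ground that “Target and starting material both keep falling”.

The flask gives it is still moving, 39.5% and 11.4%. At 1.70 equiv or 6.61 equiv of partner the target has moved by 5 points, outside the forecast's range.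

    starting material + coupling partner ⇌ target (K = 0.700 M⁻¹, k = 2.90 M⁻¹ min⁻¹)
    second substrate + coupling partner → second product (k = 6.90 M⁻¹ min⁻¹)
    target ⇌ isomer of the product (K = 0.300, k = 0.510 min⁻¹)
    coupling partner + target → over-reaction product (k = 0.220 M⁻¹ min⁻¹)

At 25.0 min, with 45% of the partner's charge left, the constant of the last step gives target a half-life of 11.6 min by the path to over-reaction product alone, against the 12.6 min I reckoned from the runs, while starting material's forward half-life is 0.88 min, far shorter. In this flask read at 90.0 min, partner stands at 31%, the same constant gives 17.0 min, and target is 5.53%.

The runs stem from a simulated flask for substances that don't exist; scatter was added.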